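**Retrosynthetic overview**
1. Target 24 ⇐ PMB removal and oxidation of the C13 carbinol ⇐ macrolactone 22.
2. Key disconnection C11–C12: SmI2 ketyl radical addition of the C11 aldehyde to the (E)-enoate of seco-aldehyde 20, closing the 14-membered carbocycle and the γ-lactone in one operation.
3. 20 ⇐ B-alkyl Suzuki coupling (C2–C3) of oxolane fragment 10 with bromodienoate 17; 17 ⇐ Nozaki–Hiyama–Kishi coupling (C12–C13) on a carboalumination-derived bromoalkene.
4. 10 ⇐ syn-crotylboration (C5, C6), cobalt-catalysed aerobic oxidative cyclization (oxolane, C9), chelate-controlled dithiane addition (C10, C11).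
5. Ring order: oxolane first (step 2), then carbocycle and lactone together (step 11).

Assumption: 4-methylpent-4-enal (1) and methyl (E)-3-iodo-2-methylprop-2-enoate (15) are taken as catalogue compounds.

Numbering used in names: ring carbons C1(CH3)=C2–C3–C4–C5(CH3)–C6–C7–C8–C9(CH3)–C10(OH)–C11–C12–C13(=O)–C14–back to C1; oxolane oxygen bridges C6 and C9; lactone is C11–O–C16(=O)–C15(H)(CH3)–C12. Target: 5R,6R,9R,10R,11S,12R,15R, (E)-C1=C2.

The route has not been run; selectivities are argued from analogy and mechanism.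

**Step 1**
Reactants: 1 4-methylpent-4-enal; 2 cis-but-2-ene
Product: 4 (3R,4R)-3,7-dimethylocta-1,7-dien-4-ol, via (Z)-crotyldiisopinocampheylborane 3 (not isolated)
Conditions: 2, KOt-Bu, n-BuLi, THF, −78 to −45 °C; (−)-Ipc2BOMe, −78 °C; BF3·OEt2; then 1, −78 °C; NaOH, H2O2
Reagents that add atoms: none
Why: Brown asymmetric crotylboration through a closed chair transition state, in which the Z-crotyl geometry gives the syn C5/C6 relationship and the (+)-α-pinene-derived isopinocampheyl groups direct attack to the Si face of the aldehyde (5R,6R).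

**Step 2**
Reactants: 4 (3R,4R)-3,7-dimethylocta-1,7-dien-4-ol
Product: 5 [(2R,5R)-5-[(2R)-but-3-en-2-yl]-2-methyloxolan-2-yl]methanol
Conditions: Co(modp)2 (10 mol %, modp = 1-morpholinocarbamoyl-4,4-dimethylpentane-1,3-dionate), O2 (1 atm), t-BuOOH, i-PrOH, 55 °C
Reagents that add atoms: dioxygen, O=O
Why: Mukaiyama aerobic oxidative cyclization, in which the alkoxide bound to divalent cobalt adds 5-exo to the 1,1-disubstituted alkene with the C6 side chain pseudo-equatorial to give the 2,5-trans oxolane (9R), and the primary carbon radical is trapped by O2 and reduced to the C10 hydroxymethyl group; the vinyl group cannot reach a five-membered transition state.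

**Step 3**
Reactants: 5 [(2R,5R)-5-[(2R)-but-3-en-2-yl]-2-methyloxolan-2-yl]methanol
Product: 6 (2R,5R)-5-[(2R)-but-3-en-2-yl]-2-methyloxolane-2-carbaldehyde
Conditions: TEMPO (cat.), PhI(OAc)2, CH2Cl2, rt
Reagents that add atoms: none
Why: Oxoammonium oxidation of the primary alcohol to an aldehyde that has no α-hydrogen, so C9 cannot epimerize.

**Step 4**
Reactants: 6 (2R,5R)-5-[(2R)-but-3-en-2-yl]-2-methyloxolane-2-carbaldehyde; 7 1,3-dithiane
Product: 9 (S)-[(2R,5R)-5-[(2R)-but-3-en-2-yl]-2-methyloxolan-2-yl](1,3-dithian-2-yl)methanol, via 2-lithio-1,3-dithiane 8 (not isolated)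
Conditions: 7, n-BuLi, THF, −30 °C; MgBr2·OEt2, −78 °C; then 6
Reagents that add atoms: none
Why: Corey–Seebach dithiane addition under Cram-chelate control, with MgBr2 bridging the aldehyde and oxolane oxygens so the nucleophile attacks from the face of the C9 methyl, anti to ring carbon C8, giving the syn O9/O10 arrangement of the target (the descriptor reads S only because sulfur raises the priority of C11).

**Step 5**
Reactants: 9 (S)-[(2R,5R)-5-[(2R)-but-3-en-2-yl]-2-methyloxolan-2-yl](1,3-dithian-2-yl)methanol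
Product: 10 2-[(S)-{(2R,5R)-5-[(2R)-but-3-en-2-yl]-2-methyloxolan-2-yl}[(4-methoxyphenyl)methoxy]methyl]-1,3-dithiane
Conditions: KH, PMBCl, Bu4NI (cat.), THF, 0 °C to rt
Reagents that add atoms: 4-methoxybenzyl chloride, COc1ccc(CCl)cc1
Why: Williamson etherification; the PMB ether masks C10–OH through the later oxidation and supplies the chelating α-alkoxy group used in step 11.

**Step 6**
Reactants: 11 but-3-yn-1-ol
Product: 13 (3E)-4-bromo-3-methylbut-3-en-1-ol, via alkenyldimethylalane 12 (not isolated)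
Conditions: AlMe3, Cp2ZrCl2 (cat.), CH2Cl2, 0 °C to rt; NBS, THF, −30 °C
Reagents that add atoms: trimethylaluminium, C[Al](C)C; N-bromosuccinimide, BrN1C(=O)CCC1=O
Why: Negishi zirconium-catalysed syn-carboalumination puts CH3 on the internal and aluminium on the terminal alkyne carbon cis to each other, and bromodealumination with retention gives the (E)-bromoalkene (C14 trans to Br).

**Step 7**
Reactants: 13 (3E)-4-bromo-3-methylbut-3-en-1-ol
Product: 14 (3E)-4-bromo-3-methylbut-3-enal
Conditions: Dess–Martin periodinane, NaHCO3, CH2Cl2, 0 °C; used crude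
Reagents that add atoms: none
Why: Buffered Dess–Martin oxidation gives the β,γ-unsaturated aldehyde without migration of the double bond into conjugation.

**Step 8**
Reactants: 14 (3E)-4-bromo-3-methylbut-3-enal; 15 methyl (E)-3-iodo-2-methylprop-2-enoate
Product: 17 methyl (2E,6E)-7-bromo-4-hydroxy-2,6-dimethylhepta-2,6-dienoate (both C4 epimers), via alkenylchromium dichloride 16 (not isolated)
Conditions: CrCl2, NiCl2 (cat.), DMSO, rt
Reagents that add atoms: none
Why: Nozaki–Hiyama–Kishi coupling, in which the β-iodoenoate is activated by nickel and transferred to chromium much faster than the unactivated bromoalkene and the alkenylchromium adds to the aldehyde with retention of E geometry; the new carbinol (C13) is unselective but is oxidized in step 12.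

**Step 9**
Reactants: 10 2-[(S)-{(2R,5R)-5-[(2R)-but-3-en-2-yl]-2-methyloxolan-2-yl}[(4-methoxyphenyl)methoxy]methyl]-1,3-dithiane; 17 methyl (2E,6E)-7-bromo-4-hydroxy-2,6-dimethylhepta-2,6-dienoate
Product: 19 methyl (2E,6E,10R)-10-[(2R,5R)-5-[(S)-(1,3-dithian-2-yl)[(4-methoxyphenyl)methoxy]methyl]-5-methyloxolan-2-yl]-4-hydroxy-2,6-dimethylundeca-2,6-dienoate, via B-alkyl-9-BBN adduct 18 (not isolated)
Conditions: 10, 9-BBN, THF, rt; then 17, Pd(dppf)Cl2, AsPh3, Cs2CO3, DMF/H2O, rt
Reagents that add atoms: none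
Why: B-alkyl Suzuki–Miyaura coupling: anti-Markovnikov hydroboration of the only terminal alkene, then sp3–sp2 coupling with retention of the bromoalkene geometry forms C2–C3 and the (E)-C1=C2 alkene.

**Step 10**
Reactants: 19 methyl (2E,6E,10R)-10-[(2R,5R)-5-[(S)-(1,3-dithian-2-yl)[(4-methoxyphenyl)methoxy]methyl]-5-methyloxolan-2-yl]-4-hydroxy-2,6-dimethylundeca-2,6-dienoate
Product: 20 methyl (2E,6E,10R)-4-hydroxy-10-[(2R,5R)-5-[(1S)-1-[(4-methoxyphenyl)methoxy]-2-oxoethyl]-5-methyloxolan-2-yl]-2,6-dimethylundeca-2,6-dienoate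
Conditions: MeI, CaCO3, MeCN/H2O, 45 °C; used directly
Reagents that add atoms: water, O
Why: S-methylation and hydrolysis of the dithioacetal under buffered neutral conditions leaves the alkenes, PMB ether, ester and allylic alcohol untouched and avoids epimerization at C10.

**Step 11**
Reactants: 20 methyl (2E,6E,10R)-4-hydroxy-10-[(2R,5R)-5-[(1S)-1-[(4-methoxyphenyl)methoxy]-2-oxoethyl]-5-methyloxolan-2-yl]-2,6-dimethylundeca-2,6-dienoate
Product: 22 C10-O-PMB C13-hydroxy macrolactone (13-hydroxy analogue of 24 as its PMB ether; C5 C6 C9 C10 C11 C12 C15 configured as in 24; both C13 epimers), via C15-epimeric macrolactone mixture 21 (not isolated)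
Conditions: SmI2 (3 equiv), t-BuOH, THF, −78 to 0 °C, slow addition to 1 mM; then DBU, PhMe, 50 °C
Reagents that add atoms: none
Why: Proposed new method: SmI2 reduces the aldehyde to a ketyl radical held in a five-membered chelate by trivalent samarium and the C10 OPMB oxygen, which adds 14-exo to C12 of the (E)-enoate through the samarium-bridged ketyl/ester transition state of the bimolecular reaction (attack anti to C9 sets 11S, the chelate gives the cis C11/C12 fusion), the C11 samarium alkoxide then closes the γ-lactone with loss of methanol and DBU equilibrates C15 to the methyl-trans 15R epimer; closest known reactions are the intermolecular SmI2 aldehyde–crotonate γ-lactone synthesis (cis-β,γ selective) and medium-ring SmI2 ketyl–olefin cyclizations.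

**Step 12**
Reactants: 22 C10-O-PMB C13-hydroxy macrolactone
Product: 23 C10-O-PMB ether of 24 (5R,6R,9R,10R,11S,12R,15R)
Conditions: Dess–Martin periodinane, NaHCO3, CH2Cl2, 0 °C
Reagents that add atoms: none
Why: Dess–Martin oxidation of the only free alcohol converges both C13 epimers to the ketone under buffered, non-basic conditions that avoid C12 epimerization, β-elimination of the lactone oxygen and conjugation of the C1=C2 alkene.

**Step 13**
Reactants: 23 C10-O-PMB ether of 24
Product: 24 target CNP0386136.3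
Conditions: DDQ, CH2Cl2/pH 7 buffer, 0 °C
Reagents that add atoms: none
Why: Oxidative PMB ether cleavage by DDQ (electron transfer from the anisyl ring, hydrolysis of the oxocarbenium ion) is neutral and leaves the β,γ-unsaturated ketone, lactone and trisubstituted alkene intact.

**Compound list**
1 | 4-methylpent-4-enal | CC(=C)CCC=O | starting material
2 | cis-but-2-ene | C/C=C\C | starting material
3 | (Z)-crotyldiisopinocampheylborane (isopinocampheyl groups from (+)-α-pinene) | C/C=C\CB([C@@H]1C[C@@H]2C[C@@H](C2(C)C)[C@H]1C)[C@@H]1C[C@@H]2C[C@@H](C2(C)C)[C@H]1C | intermediate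
4 | (3R,4R)-3,7-dimethylocta-1,7-dien-4-ol | C=C[C@@H](C)[C@H](O)CCC(C)=C | intermediate
5 | [(2R,5R)-5-[(2R)-but-3-en-2-yl]-2-methyloxolan-2-yl]methanol | C=C[C@@H](C)[C@H]1CC[C@@](C)(O1)CO | intermediate
6 | (2R,5R)-5-[(2R)-but-3-en-2-yl]-2-methyloxolane-2-carbaldehyde | C=C[C@@H](C)[C@H]1CC[C@@](C)(O1)C=O | intermediate
7 | 1,3-dithiane | C1CSCSC1 | starting material
8 | 2-lithio-1,3-dithiane | [Li]C1SCCCS1 | intermediate
9 | (S)-[(2R,5R)-5-[(2R)-but-3-en-2-yl]-2-methyloxolan-2-yl](1,3-dithian-2-yl)methanol | C=C[C@@H](C)[C@H]1CC[C@@](C)(O1)[C@H](O)C1SCCCS1 | intermediate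
10 | 2-[(S)-{(2R,5R)-5-[(2R)-but-3-en-2-yl]-2-methyloxolan-2-yl}[(4-methoxyphenyl)methoxy]methyl]-1,3-dithiane | C=C[C@@H](C)[C@H]1CC[C@@](C)(O1)[C@H](OCc1ccc(OC)cc1)C1SCCCS1 | intermediate
11 | but-3-yn-1-ol | C#CCCO | starting material
12 | [(E)-4-(dimethylalumanyloxy)-2-methylbut-1-en-1-yl]dimethylalane | C[Al](C)OCC/C(C)=C/[Al](C)C | intermediate
13 | (3E)-4-bromo-3-methylbut-3-en-1-ol | OCC/C(C)=C/Br | intermediate
14 | (3E)-4-bromo-3-methylbut-3-enal | O=CC/C(C)=C/Br | intermediate
15 | methyl (E)-3-iodo-2-methylprop-2-enoate | COC(=O)/C(C)=C/I | starting material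
16 | methyl (E)-3-(dichlorochromio)-2-methylprop-2-enoate (trivalent chromium) | COC(=O)/C(C)=C/[Cr](Cl)Cl | intermediate
17 | methyl (2E,6E)-7-bromo-4-hydroxy-2,6-dimethylhepta-2,6-dienoate (both C4 epimers) | COC(=O)/C(C)=C/C(O)C/C(C)=C/Br | intermediate
18 | 9-[(3R)-3-{(2R,5R)-5-[(S)-(1,3-dithian-2-yl)[(4-methoxyphenyl)methoxy]methyl]-5-methyloxolan-2-yl}butyl]-9-borabicyclo[3.3.1]nonane | B1(C2CCCC1CCC2)CC[C@@H](C)[C@H]3CC[C@@](C)(O3)[C@H](OCc4ccc(OC)cc4)C5SCCCS5 | intermediate
19 | methyl (2E,6E,10R)-10-[(2R,5R)-5-[(S)-(1,3-dithian-2-yl)[(4-methoxyphenyl)methoxy]methyl]-5-methyloxolan-2-yl]-4-hydroxy-2,6-dimethylundeca-2,6-dienoate | COC(=O)/C(C)=C/C(O)C/C(C)=C/CC[C@@H](C)[C@H]1CC[C@@](C)(O1)[C@H](OCc1ccc(OC)cc1)C1SCCCS1 | intermediate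
20 | methyl (2E,6E,10R)-4-hydroxy-10-[(2R,5R)-5-[(1S)-1-[(4-methoxyphenyl)methoxy]-2-oxoethyl]-5-methyloxolan-2-yl]-2,6-dimethylundeca-2,6-dienoate | COC(=O)/C(C)=C/C(O)C/C(C)=C/CC[C@@H](C)[C@H]1CC[C@@](C)(O1)[C@H](OCc1ccc(OC)cc1)C=O | intermediate
21 | macrolactone alcohol as 22 but both C15 epimers | C/C1=C\CC[C@@H](C)[C@H]2CC[C@@](C)(O2)[C@H](OCc3ccc(OC)cc3)[C@H]2OC(=O)C(C)[C@H]2C(O)C1 | intermediate
22 | C10-O-PMB C13-hydroxy macrolactone (ring carbons and lactone as in 24, C13 carbinol as both epimers, all other stereocentres as in 24) | C/C1=C\CC[C@@H](C)[C@H]2CC[C@@](C)(O2)[C@H](OCc3ccc(OC)cc3)[C@H]2OC(=O)[C@H](C)[C@H]2C(O)C1 | intermediate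
23 | C10-O-(4-methoxybenzyl) ether of 24 (5R,6R,9R,10R,11S,12R,15R) | C/C1=C\CC[C@@H](C)[C@H]2CC[C@@](C)(O2)[C@H](OCc3ccc(OC)cc3)[C@H]2OC(=O)[C@H](C)[C@H]2C(=O)C1 | intermediate
24 | CNP0386136.3: (E)-C1=C2 14-membered carbocycle with 6,9-oxolane bridge, C10 hydroxyl, C13 ketone and cis-fused α-methyl-γ-lactone; 5R,6R,9R,10R,11S,12R,15R | C/C1=C\CC[C@@H](C)[C@H]2CC[C@@](C)(O2)[C@H](O)[C@H]2OC(=O)[C@H](C)[C@H]2C(=O)C1 | target

**Totals**
Total steps: 13. Longest linear sequence: 10 (steps 1–5 and 9–13); steps 6–8 build the second branch.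

**Steps most likely to fail**

Step 11 (ring-closing ketyl addition). A 14-membered ketyl–olefin closure onto a trisubstituted enoate is unprecedented. Ketyl over-reduction, loss of the α-OPMB group, pinacol dimers, or a mismatched C13 epimer could erode yield or the C11/C12 selectivity, and the free C13 hydroxyl could translactonize under DBU. Fallback: reverse the order of the two bond formations. Set out from 10 and cleave the dithiane (MeI, CaCO3, MeCN/H2O) to the α-PMB-oxy aldehyde F1. Couple F1 with 17 intermolecularly (SmI2, t-BuOH, THF, −78 to 0 °C; then DBU), which is the precedented bimolecular aldehyde–enoate γ-lactone synthesis, to give the bromoalkenyl lactone F2. Hydroborate its terminal alkene with 9-BBN to the B-alkyl borane F3 and close the carbocycle by intramolecular B-alkyl Suzuki–Miyaura coupling (Pd(dppf)Cl2, AsPh3, Cs2CO3, DMF/THF/H2O, high dilution). This comes back to the route at 22.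

Step 4 (C10 configuration). A lithiated dithiane may not respect the magnesium chelate, and discrimination between the C9 methyl and the ring CH2 is subtle. Fallback: set out from 6 with a Grignard reagent, for which chelate control is most reliable. (i-PrO)Me2SiCH2MgCl with MgBr2·OEt2 gives the β-hydroxy silane F4, and Tamao oxidation (H2O2, KF, KHCO3, THF/MeOH) gives the diol F5. 4-MeOC6H4CH(OMe)2 with PPTS gives the 4-methoxybenzylidene acetal F6, and i-Bu2AlH (CH2Cl2, −78 to 0 °C) opens it to the secondary PMB ether with free primary alcohol F7. Hydroboration to the borane F8 and Suzuki coupling with 17 under the step 9 conditions give the hydroxy ester F9. Selective oxidation of its primary alcohol (TEMPO, PhI(OAc)2) rejoins the route at 20.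

Step 2 (trans selectivity at the quaternary oxolane carbon). Cobalt-catalysed cyclization onto a 1,1-disubstituted alkene may be less selective than with terminal alkenes. Fallback: set out from 4 and use a polar metal-oxo cyclization in place of the radical one. Re2O7 with (CF3CO)2O (trifluoroacetyl perrhenate, heptavalent rhenium) in CH2Cl2, then aqueous NaOH/H2O2 work-up, effects a trans-selective syn-oxidative cyclization of the bishomoallylic perrhenate ester and gives 5 directly. It makes no new compound (F0) and comes back at 5.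

**Further compounds**
F1 | step 11 | (2S)-2-[(2R,5R)-5-[(2R)-but-3-en-2-yl]-2-methyloxolan-2-yl]-2-[(4-methoxyphenyl)methoxy]acetaldehyde | C=C[C@@H](C)[C@H]1CC[C@@](C)(O1)[C@H](OCc1ccc(OC)cc1)C=O
F2 | step 11 | bromoalkenyl γ-lactone: 3-methyl-4-[(4E)-5-bromo-1-hydroxy-4-methylpent-4-en-1-yl]-5-[(R)-{(2R,5R)-5-[(2R)-but-3-en-2-yl]-2-methyloxolan-2-yl}[(4-methoxyphenyl)methoxy]methyl]oxolan-2-one, lactone centres as C15, C12, C11 of 24 | C=C[C@@H](C)[C@H]1CC[C@@](C)(O1)[C@H](OCc1ccc(OC)cc1)[C@H]1OC(=O)[C@H](C)[C@H]1C(O)C/C(C)=C/Br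
F3 | step 11 | B-alkyl-9-BBN adduct of F2 (boron on the former terminal alkene carbon C3) | B1(C2CCCC1CCC2)CC[C@@H](C)[C@H]3CC[C@@](C)(O3)[C@H](OCc4ccc(OC)cc4)[C@H]5OC(=O)[C@H](C)[C@H]5C(O)C/C(C)=C/Br
F4 | step 4 | (1S)-1-[(2R,5R)-5-[(2R)-but-3-en-2-yl]-2-methyloxolan-2-yl]-2-[dimethyl(propan-2-yloxy)silyl]ethan-1-ol | C=C[C@@H](C)[C@H]1CC[C@@](C)(O1)[C@H](O)C[Si](C)(C)OC(C)C
F5 | step 4 | (1R)-1-[(2R,5R)-5-[(2R)-but-3-en-2-yl]-2-methyloxolan-2-yl]ethane-1,2-diol | C=C[C@@H](C)[C@H]1CC[C@@](C)(O1)[C@H](O)CO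
F6 | step 4 | (4R)-4-[(2R,5R)-5-[(2R)-but-3-en-2-yl]-2-methyloxolan-2-yl]-2-(4-methoxyphenyl)-1,3-dioxolane (acetal epimers) | C=C[C@@H](C)[C@H]1CC[C@@](C)(O1)[C@H]1COC(c2ccc(OC)cc2)O1
F7 | step 4 | (2R)-2-[(2R,5R)-5-[(2R)-but-3-en-2-yl]-2-methyloxolan-2-yl]-2-[(4-methoxyphenyl)methoxy]ethan-1-ol | C=C[C@@H](C)[C@H]1CC[C@@](C)(O1)[C@H](OCc1ccc(OC)cc1)CO
F8 | step 4 | B-alkyl-9-BBN adduct of F7 | B1(C2CCCC1CCC2)CC[C@@H](C)[C@H]3CC[C@@](C)(O3)[C@H](OCc4ccc(OC)cc4)CO
F9 | step 4 | methyl (2E,6E,10R)-4-hydroxy-10-[(2R,5R)-5-[(1R)-2-hydroxy-1-[(4-methoxyphenyl)methoxy]ethyl]-5-methyloxolan-2-yl]-2,6-dimethylundeca-2,6-dienoate | COC(=O)/C(C)=C/C(O)C/C(C)=C/CC[C@@H](C)[C@H]1CC[C@@](C)(O1)[C@H](OCc1ccc(OC)cc1)CO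
F0 | step 2 | none | none
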